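**Plan**

- Retrosynthesis: the C6–C6' biaryl bond is cut (Suzuki–Miyaura) into a (2R,3R,4R) bromide and a (2R,3R,4S) boronate, both from one 6-bromo flavan-3,4-diol. Its C3–C4 bond is cut (pinacol) to an (R)-dialdehyde, and the O1–C2 bond is cut to a salicylaldehyde phenol and a cinnamyl carbonate.
- Forward: ring A phenol 4 and carbonate 8 are joined at O1–C2, the vinyl group is ozonized, and ring C is closed by C3–C4 pinacol coupling to the trans-diol 12. Part of 12 is inverted at C4 (oxidation, then reduction) to the all-cis diol 14, part is borylated to 15; coupling and hydrogenolysis finish the route.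
- Enabling feature: C4 (formyl carbon on C4a of ring A) and C3 (formyl carbon next to C2) are 1,6-related across C4a–C8a–O1–C2. In the forming ring C the axial site at C3 is flanked only by O1 and sp2 C4a, so two bulky titanium alkoxides can sit trans-diaxial while the C2 aryl group stays equatorial.
- Stereochemistry: C2 comes from an iridium-catalysed asymmetric allylic etherification. C3 and C4 of the trans half come from C2 in the key step. C4 of the cis half comes from axial hydride delivery to the 4-ketone.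

Key step: step 9

Assumption: the 6,6' biaryl axis has only two ortho substituents and is taken as freely rotating, so no axial configuration is set; in step 7 the ligand enantiomer is the one that gives the S ether.

**Step 1**
Reactants: 1 2,3,4-trihydroxybenzaldehyde
Product: 2 2,3,4-tris(benzyloxy)benzaldehyde
Conditions: BnBr (3.3 equiv), K2CO3, DMF, 60 °C
Reagents that add atoms: benzyl bromide, BrCc1ccccc1
Why: Williamson etherification of all three phenols under carbonate conditions should give the robust benzyl ethers that carry through the route.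

**Step 2**
Reactants: 2 2,3,4-tris(benzyloxy)benzaldehyde
Product: 3 3,4-bis(benzyloxy)-2-hydroxybenzaldehyde
Conditions: MgBr2·OEt2 (1.2 equiv), toluene/Et2O, 80 °C; then 1 M HCl
Reagents that add atoms: none
Why: Chelation of magnesium between the formyl oxygen and the ortho ether oxygen should direct bromide to the 2-O-benzyl group only (chelation-controlled ortho-debenzylation), freeing the phenol that becomes O1.

**Step 3**
Reactants: 3 3,4-bis(benzyloxy)-2-hydroxybenzaldehyde
Product: 4 3,4-bis(benzyloxy)-5-bromo-2-hydroxybenzaldehyde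
Conditions: NBS (1.05 equiv), MeCN, 0 °C to rt
Reagents that add atoms: N-bromosuccinimide, O=C1CCC(=O)N1Br
Why: Electrophilic aromatic bromination should go to C5 (the future C6), the only position para to the free phenol, ortho to the 4-benzyloxy group and meta to the formyl group.

**Step 4**
Reactants: 5 4-(benzyloxy)benzaldehyde
Product: 6 ethyl (E)-3-[4-(benzyloxy)phenyl]prop-2-enoate
Conditions: (EtO)2P(O)CH2CO2Et, NaH, THF, 0 °C to rt
Reagents that add atoms: triethyl phosphonoacetate, CCOC(=O)CP(=O)(OCC)OCC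
Why: The Horner–Wadsworth–Emmons olefination of an aryl aldehyde with a stabilized phosphonate should give the E-cinnamate.

**Step 5**
Reactants: 6 ethyl (E)-3-[4-(benzyloxy)phenyl]prop-2-enoate
Product: 7 (E)-3-[4-(benzyloxy)phenyl]prop-2-en-1-ol
Conditions: i-Bu2AlH (2.2 equiv), CH2Cl2, −78 °C; aq. potassium sodium tartrate
Reagents that add atoms: none
Why: 1,2-Reduction of the unsaturated ester with the aluminium hydride should give the allylic alcohol without touching the alkene geometry.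

**Step 6**
Reactants: 7 (E)-3-[4-(benzyloxy)phenyl]prop-2-en-1-ol
Product: 8 (E)-3-[4-(benzyloxy)phenyl]prop-2-en-1-yl methyl carbonate
Conditions: ClCO2Me, pyridine, CH2Cl2, 0 °C
Reagents that add atoms: methyl chloroformate, COC(Cl)=O
Why: Acylation of the primary allylic alcohol installs the carbonate leaving group needed for allyl–iridium formation.

**Step 7**
Reactants: 4 3,4-bis(benzyloxy)-5-bromo-2-hydroxybenzaldehyde; 8 (E)-3-[4-(benzyloxy)phenyl]prop-2-en-1-yl methyl carbonate
Product: 9 (S)-3,4-bis(benzyloxy)-2-({1-[4-(benzyloxy)phenyl]prop-2-en-1-yl}oxy)-5-bromobenzaldehyde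
Conditions: LiN(SiMe3)2 (1.0 equiv, forms the lithium aryloxide of 4); [Ir(cod)Cl]2 (2 mol%), (1,1'-binaphthyl-2,2'-diyl) N,N-bis(1-phenylethyl)phosphoramidite (4 mol%), pre-activated with n-PrNH2; THF, rt to 50 °C
Reagents that add atoms: none
Why: In this iridium-catalysed asymmetric allylic etherification the cyclometalated iridium phosphoramidite complex should send the aryloxide to the aryl-substituted allyl terminus and set the future C2 by catalyst control (S in the ether only because the CIP priorities differ from those in the flavan).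

**Step 8**
Reactants: 9 (S)-3,4-bis(benzyloxy)-2-({1-[4-(benzyloxy)phenyl]prop-2-en-1-yl}oxy)-5-bromobenzaldehyde
Product: 11 (R)-3,4-bis(benzyloxy)-2-{1-[4-(benzyloxy)phenyl]-2-oxoethoxy}-5-bromobenzaldehyde, via secondary ozonide 10 (not isolated)
Conditions: O3, CH2Cl2, −78 °C (Sudan Red 7B end point); PPh3, −78 °C to rt; crude product used at once
Reagents that add atoms: ozone, [O-][O+]=O
Why: Ozonolysis of the only alkene (arenes and benzyl ethers react far more slowly at −78 °C) and reductive cleavage of the ozonide with PPh3 should give the dialdehyde under neutral conditions that do not enolize the labile C2–H, so the stereocenter is untouched.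

**Step 9**
Reactants: 11 (R)-3,4-bis(benzyloxy)-2-{1-[4-(benzyloxy)phenyl]-2-oxoethoxy}-5-bromobenzaldehyde
Product: 12 (2R,3R,4S)-7,8-bis(benzyloxy)-2-[4-(benzyloxy)phenyl]-6-bromochromane-3,4-diol
Conditions: Cp2TiPh (2.5 equiv, from Cp2TiCl2, i-PrMgCl then PhMgBr), THF (0.02 M), −78 °C to rt; aq. NaHCO3, air, filtration through Celite
Reagents that add atoms: none
Why: Monomeric Cp2TiPh (trivalent titanium) reduces the aryl aldehyde to a titanium-bound benzylic ketyl at C4, which adds to the titanium-activated formyl carbon C3 (or couples with its ketyl), leaving two tetravalent titanium alkoxides that aqueous work-up hydrolyses to the diol. The closest known reaction type is the trans-selective pinacol cyclization of 1,6-dialdehydes to six-membered 1,2-diols with this reagent. Ring C closes in the 6-exo-trig mode (attack at the carbon of the C3=O bond, whose oxygen stays outside the ring). C3 and C4 are set together: the two bulky, non-bridging Cp2(Ph)Ti–O groups take the antiperiplanar (trans-diaxial) arrangement, which costs little here because the axial site at C3 is flanked only by O1 and sp2 C4a and a pseudo-axial C4–O bond avoids the peri hydrogen at C5, while C2 relays the absolute sense because its aryl group stays equatorial (an axial aryl would meet the axial C4–O–Ti group), so that O3 ends cis and O4 trans to the aryl group, i.e. 3R,4S. The step needs trans over cis diol selectivity, facial selectivity at C3, ring closure over dimerization and survival of the labile C2–H, which the non-chelating reagent, the short C4a–C8a–O1–C2 tether at high dilution, and neutral low-temperature conditions that leave the aryl bromide and benzyl ethers alone should secure.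

**Step 10**
Reactants: 12 (2R,3R,4S)-7,8-bis(benzyloxy)-2-[4-(benzyloxy)phenyl]-6-bromochromane-3,4-diol
Product: 13 (2R,3S)-7,8-bis(benzyloxy)-2-[4-(benzyloxy)phenyl]-6-bromo-3-hydroxychroman-4-one
Conditions: activated MnO2 (20 equiv), CH2Cl2, rt
Reagents that add atoms: none
Why: MnO2 should oxidize only the benzylic C4 alcohol to the aryl ketone, since the non-benzylic C3 hydroxyl is inert and the trans-diaxial diol cannot form the cyclic manganese ester needed for glycol cleavage, and the neutral conditions leave C2 and C3 (2,3-cis) untouched.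

**Step 11**
Reactants: 13 (2R,3S)-7,8-bis(benzyloxy)-2-[4-(benzyloxy)phenyl]-6-bromo-3-hydroxychroman-4-one
Product: 14 (2R,3R,4R)-7,8-bis(benzyloxy)-2-[4-(benzyloxy)phenyl]-6-bromochromane-3,4-diol
Conditions: NaBH4, CeCl3·7H2O, MeOH/THF, −78 °C
Reagents that add atoms: none
Why: In this Luche reduction the C3 hydroxyl of the 2,3-cis ketol is axial, so hydride should add to C4 axially from the face anti to it (Felkin–Anh and steric control agree) and place the new hydroxyl cis to O3 (4R), at a temperature at which the cis ketol should not epimerize.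

**Step 12**
Reactants: 12 (2R,3R,4S)-7,8-bis(benzyloxy)-2-[4-(benzyloxy)phenyl]-6-bromochromane-3,4-diol
Product: 15 (2R,3R,4S)-7,8-bis(benzyloxy)-2-[4-(benzyloxy)phenyl]-6-(4,4,5,5-tetramethyl-1,3,2-dioxaborolan-2-yl)chromane-3,4-diol
Conditions: B2pin2, Pd(dppf)Cl2 (5 mol%), KOAc, 1,4-dioxane, 85 °C
Reagents that add atoms: bis(pinacolato)diboron, CC1(C)OB(OC1(C)C)B1OC(C)(C)C(C)(C)O1
Why: Miyaura borylation of the aryl bromide with the weak base KOAc should tolerate the free trans-diaxial diol, which cannot chelate boron, and leaves all stereocenters alone.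

**Step 13**
Reactants: 14 (2R,3R,4R)-7,8-bis(benzyloxy)-2-[4-(benzyloxy)phenyl]-6-bromochromane-3,4-diol; 15 (2R,3R,4S)-7,8-bis(benzyloxy)-2-[4-(benzyloxy)phenyl]-6-(4,4,5,5-tetramethyl-1,3,2-dioxaborolan-2-yl)chromane-3,4-diol
Product: 16 (2R,3R,4R)-7,8-bis(benzyloxy)-2-[4-(benzyloxy)phenyl]-6-{(2R,3R,4S)-7,8-bis(benzyloxy)-2-[4-(benzyloxy)phenyl]-3,4-dihydroxychroman-6-yl}chromane-3,4-diol
Conditions: Pd(OAc)2 (5 mol%), SPhos (10 mol%), K3PO4, toluene/H2O, 70 °C
Reagents that add atoms: none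
Why: Suzuki–Miyaura cross-coupling with a bulky electron-rich biaryl phosphine should join the two mono-ortho-alkoxy aryl partners at C6–C6' under aqueous base, which does not ionize the benzylic C4 hydroxyls.

**Step 14**
Reactants: 16 (2R,3R,4R)-7,8-bis(benzyloxy)-2-[4-(benzyloxy)phenyl]-6-{(2R,3R,4S)-7,8-bis(benzyloxy)-2-[4-(benzyloxy)phenyl]-3,4-dihydroxychroman-6-yl}chromane-3,4-diol
Product: 17 (2R,3R,4R)-6-[(2R,3R,4S)-3,4,7,8-tetrahydroxy-2-(4-hydroxyphenyl)chroman-6-yl]-2-(4-hydroxyphenyl)chromane-3,4,7,8-tetrol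
Conditions: H2 (1 atm), Pd(OH)2/C, degassed THF/MeOH, rt; filtration under argon
Reagents that add atoms: none
Why: Hydrogenolysis of the six aryl benzyl ethers under neutral conditions should be much faster than cleavage of the benzylic C4–OH and C2–O1 bonds, so the free polyphenol should result with all six stereocenters unchanged.

**Compound list**

1 | 2,3,4-trihydroxybenzaldehyde | O=Cc1ccc(O)c(O)c1O | starting material
2 | 2,3,4-tris(benzyloxy)benzaldehyde | O=Cc1ccc(OCc2ccccc2)c(OCc2ccccc2)c1OCc1ccccc1 | intermediate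
3 | 3,4-bis(benzyloxy)-2-hydroxybenzaldehyde | O=Cc1ccc(OCc2ccccc2)c(OCc2ccccc2)c1O | intermediate
4 | 3,4-bis(benzyloxy)-5-bromo-2-hydroxybenzaldehyde | O=Cc1cc(Br)c(OCc2ccccc2)c(OCc2ccccc2)c1O | intermediate
5 | 4-(benzyloxy)benzaldehyde | O=Cc1ccc(OCc2ccccc2)cc1 | starting material
6 | ethyl (E)-3-[4-(benzyloxy)phenyl]prop-2-enoate | CCOC(=O)/C=C/c1ccc(OCc2ccccc2)cc1 | intermediate
7 | (E)-3-[4-(benzyloxy)phenyl]prop-2-en-1-ol | OC/C=C/c1ccc(OCc2ccccc2)cc1 | intermediate
8 | (E)-3-[4-(benzyloxy)phenyl]prop-2-en-1-yl methyl carbonate | COC(=O)OC/C=C/c1ccc(OCc2ccccc2)cc1 | intermediate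
9 | (S)-3,4-bis(benzyloxy)-2-({1-[4-(benzyloxy)phenyl]prop-2-en-1-yl}oxy)-5-bromobenzaldehyde | c1ccc(cc1)COc1ccc(cc1)[C@H](C=C)Oc1c(C=O)cc(Br)c(OCc2ccccc2)c1OCc1ccccc1 | intermediate
10 | (R)-3,4-bis(benzyloxy)-2-{[4-(benzyloxy)phenyl](1,2,4-trioxolan-3-yl)methoxy}-5-bromobenzaldehyde (secondary ozonide, trioxolane carbon as a mixture of epimers) | c1ccc(cc1)COc1ccc(cc1)[C@H](C2OCOO2)Oc1c(C=O)cc(Br)c(OCc2ccccc2)c1OCc1ccccc1 | intermediate
11 | (R)-3,4-bis(benzyloxy)-2-{1-[4-(benzyloxy)phenyl]-2-oxoethoxy}-5-bromobenzaldehyde | c1ccc(cc1)COc1ccc(cc1)[C@H](C=O)Oc1c(C=O)cc(Br)c(OCc2ccccc2)c1OCc1ccccc1 | intermediate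
12 | (2R,3R,4S)-7,8-bis(benzyloxy)-2-[4-(benzyloxy)phenyl]-6-bromochromane-3,4-diol (2,3-cis-3,4-trans) | c1ccc(cc1)COc1ccc(cc1)[C@H]1Oc2c(cc(Br)c(OCc3ccccc3)c2OCc2ccccc2)[C@H](O)[C@H]1O | intermediate
13 | (2R,3S)-7,8-bis(benzyloxy)-2-[4-(benzyloxy)phenyl]-6-bromo-3-hydroxychroman-4-one (2,3-cis) | c1ccc(cc1)COc1ccc(cc1)[C@H]1Oc2c(cc(Br)c(OCc3ccccc3)c2OCc2ccccc2)C(=O)[C@H]1O | intermediate
14 | (2R,3R,4R)-7,8-bis(benzyloxy)-2-[4-(benzyloxy)phenyl]-6-bromochromane-3,4-diol (all-cis) | c1ccc(cc1)COc1ccc(cc1)[C@H]1Oc2c(cc(Br)c(OCc3ccccc3)c2OCc2ccccc2)[C@@H](O)[C@H]1O | intermediate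
15 | (2R,3R,4S)-7,8-bis(benzyloxy)-2-[4-(benzyloxy)phenyl]-6-(4,4,5,5-tetramethyl-1,3,2-dioxaborolan-2-yl)chromane-3,4-diol | c1ccc(cc1)COc1ccc(cc1)[C@H]1Oc2c(cc(B3OC(C)(C)C(C)(C)O3)c(OCc3ccccc3)c2OCc2ccccc2)[C@H](O)[C@H]1O | intermediate
16 | (2R,3R,4R)-7,8-bis(benzyloxy)-2-[4-(benzyloxy)phenyl]-6-{(2R,3R,4S)-7,8-bis(benzyloxy)-2-[4-(benzyloxy)phenyl]-3,4-dihydroxychroman-6-yl}chromane-3,4-diol | C(c1ccccc1)Oc1ccc([C@H]2Oc3c(cc(-c4cc5c(c(OCc6ccccc6)c4OCc4ccccc4)O[C@H](c4ccc(OCc6ccccc6)cc4)[C@H](O)[C@H]5O)c(OCc4ccccc4)c3OCc3ccccc3)[C@@H](O)[C@H]2O)cc1 | intermediate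
17 | (2R,3R,4R)-6-[(2R,3R,4S)-3,4,7,8-tetrahydroxy-2-(4-hydroxyphenyl)chroman-6-yl]-2-(4-hydroxyphenyl)chromane-3,4,7,8-tetrol | Oc1ccc([C@H]2Oc3c(cc(-c4cc5c(c(O)c4O)O[C@H](c4ccc(O)cc4)[C@H](O)[C@H]5O)c(O)c3O)[C@@H](O)[C@H]2O)cc1 | target

**Step count and risks**

Total steps: 14. Longest linear sequence: 10 (steps 1, 2, 3, 7, 8, 9, 10, 11, 13, 14).

1. Step 9. The facial selectivity at C3 relative to C2 may be poor if closure runs through a trans-diequatorial or a chelated cis arrangement instead of the trans-diaxial one. The C2 center of the dialdehyde may also epimerize before closure, or the C3 ketyl may expel the aryloxide. The fallback closes ring C by olefin metathesis and sets out from 9. Methylenation of the aryl aldehyde (Ph3PCH3Br, KN(SiMe3)2, THF, −78 to 0 °C) would give (S)-1-bromo-2,3-bis(benzyloxy)-4-({1-[4-(benzyloxy)phenyl]prop-2-en-1-yl}oxy)-5-vinylbenzene F1. Ring-closing metathesis (second-generation Grubbs catalyst, CH2Cl2, 40 °C) would close C3=C4 to (S)-7,8-bis(benzyloxy)-2-[4-(benzyloxy)phenyl]-6-bromo-2H-chromene F2. NBS in THF/H2O at 0 °C should add bromine anti to the 2-aryl group and water at benzylic C4, giving (2R,3S,4R)-7,8-bis(benzyloxy)-2-[4-(benzyloxy)phenyl]-3,6-dibromochroman-4-ol F3. K2CO3 in MeOH would close the oxirane on the aryl face, giving (2R,3R,4R)-7,8-bis(benzyloxy)-2-[4-(benzyloxy)phenyl]-6-bromo-3,4-epoxychromane F4. Hydrolytic opening at benzylic C4 with inversion (THF/H2O, cat. pyridinium p-toluenesulfonate, 0 °C) comes back to the route at 12.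

2. Step 7. The branched-to-linear ratio or the enantioselectivity may be low with the hindered, weakly nucleophilic aryloxide, and the electron-rich ether may re-ionize on the metal. The fallback sets out from 4. Commercial (S)-4-hydroxymandelic acid (OC(=O)[C@@H](O)c1ccc(O)cc1) would be esterified (MeOH, cat. H2SO4) to methyl (S)-2-hydroxy-2-(4-hydroxyphenyl)acetate F5 and O-benzylated (BnBr, K2CO3, acetone) to methyl (S)-2-[4-(benzyloxy)phenyl]-2-hydroxyacetate F6. Mitsunobu coupling of F6 with 4 (PPh3, DIAD, toluene, 0 °C) should proceed with inversion to methyl (R)-2-[2,3-bis(benzyloxy)-4-bromo-6-formylphenoxy]-2-[4-(benzyloxy)phenyl]acetate F7. LiBH4 (THF, 0 °C) would reduce ester and aryl aldehyde to (R)-2-[2,3-bis(benzyloxy)-4-bromo-6-(hydroxymethyl)phenoxy]-2-[4-(benzyloxy)phenyl]ethanol F8. Double oxidation with DMP (NaHCO3, CH2Cl2, 0 °C) comes back to the route at 11.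

3. Step 14. Over-reduction may occur: hydrogenolysis of the benzylic C4–O bonds, which are activated by the para oxygen, or of the C2–O1 bond, alongside oxidation of the free polyphenol on work-up. The fallback sets out from 16 and masks the four secondary hydroxyls first. Silylation (TBSOTf, 2,6-lutidine, CH2Cl2, −78 to 0 °C) would give the tetrakis(tert-butyldimethylsilyl) ether of 16 F9. Hydrogenolysis (H2, Pd(OH)2/C, EtOAc), to which benzylic silyl ethers are resistant, would give the tetrakis(tert-butyldimethylsilyl) ether of 17 F10. Near-neutral desilylation (Et3N·3HF, THF/MeCN, 0 °C to rt, degassed) comes back to the route at 17.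

**Further compounds**

F1 | step 9 | (S)-1-bromo-2,3-bis(benzyloxy)-4-({1-[4-(benzyloxy)phenyl]prop-2-en-1-yl}oxy)-5-vinylbenzene | c1ccc(cc1)COc1ccc(cc1)[C@H](C=C)Oc1c(C=C)cc(Br)c(OCc2ccccc2)c1OCc1ccccc1
F2 | step 9 | (S)-7,8-bis(benzyloxy)-2-[4-(benzyloxy)phenyl]-6-bromo-2H-chromene | c1ccc(cc1)COc1ccc(cc1)[C@H]1Oc2c(cc(Br)c(OCc3ccccc3)c2OCc2ccccc2)C=C1
F3 | step 9 | (2R,3S,4R)-7,8-bis(benzyloxy)-2-[4-(benzyloxy)phenyl]-3,6-dibromochroman-4-ol | c1ccc(cc1)COc1ccc(cc1)[C@H]1Oc2c(cc(Br)c(OCc3ccccc3)c2OCc2ccccc2)[C@@H](O)[C@@H]1Br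
F4 | step 9 | (2R,3R,4R)-7,8-bis(benzyloxy)-2-[4-(benzyloxy)phenyl]-6-bromo-3,4-epoxychromane | c1ccc(cc1)COc1ccc(cc1)[C@H]1Oc2c(cc(Br)c(OCc3ccccc3)c2OCc2ccccc2)[C@H]2O[C@@H]12
F5 | step 7 | methyl (S)-2-hydroxy-2-(4-hydroxyphenyl)acetate | COC(=O)[C@@H](O)c1ccc(O)cc1
F6 | step 7 | methyl (S)-2-[4-(benzyloxy)phenyl]-2-hydroxyacetate | COC(=O)[C@@H](O)c1ccc(OCc2ccccc2)cc1
F7 | step 7 | methyl (R)-2-[2,3-bis(benzyloxy)-4-bromo-6-formylphenoxy]-2-[4-(benzyloxy)phenyl]acetate | c1ccc(cc1)COc1ccc(cc1)[C@H](C(=O)OC)Oc1c(C=O)cc(Br)c(OCc2ccccc2)c1OCc1ccccc1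
F8 | step 7 | (R)-2-[2,3-bis(benzyloxy)-4-bromo-6-(hydroxymethyl)phenoxy]-2-[4-(benzyloxy)phenyl]ethanol | c1ccc(cc1)COc1ccc(cc1)[C@H](CO)Oc1c(CO)cc(Br)c(OCc2ccccc2)c1OCc1ccccc1
F9 | step 14 | 3,4,3',4'-tetrakis-O-(tert-butyldimethylsilyl) ether of 16 | C(c1ccccc1)Oc1ccc([C@H]2Oc3c(cc(-c4cc5c(c(OCc6ccccc6)c4OCc4ccccc4)O[C@H](c4ccc(OCc6ccccc6)cc4)[C@H](O[Si](C)(C)C(C)(C)C)[C@H]5O[Si](C)(C)C(C)(C)C)c(OCc4ccccc4)c3OCc3ccccc3)[C@@H](O[Si](C)(C)C(C)(C)C)[C@H]2O[Si](C)(C)C(C)(C)C)cc1
F10 | step 14 | 3,4,3',4'-tetrakis-O-(tert-butyldimethylsilyl) ether of 17 | Oc1ccc([C@H]2Oc3c(cc(-c4cc5c(c(O)c4O)O[C@H](c4ccc(O)cc4)[C@H](O[Si](C)(C)C(C)(C)C)[C@H]5O[Si](C)(C)C(C)(C)C)c(O)c3O)[C@@H](O[Si](C)(C)C(C)(C)C)[C@H]2O[Si](C)(C)C(C)(C)C)cc1
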